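(Its constants are assumed; what happens was integrated by code.)

A small charge of starting material, 0.10 M, met 2.50 equiv of reagent in four flasks that differed in what went in and when, and I wanted the target in each.

common to all: time 2.0 min
- west: starting material 0.10 M; reagent 2.50 equiv (fed, over 80 s); all else is in the flask from the start; the feed brings no volume worth counting
- east: starting material 0.10 M; reagent 2.50 equiv; everything together at the start
- north-west: starting material 0.10 M (fed, over 80 s); reagent 2.50 equiv; all else is in the flask from the start; the feed brings no volume worth counting
- south-east: starting material 0.10 M (in portions, 2, over 80 s); reagent 2.50 equiv; first portion at the start, last at 80 s

1. the flask that comes out highest in amount of target, in percent of the starting material charged, or "all alike" when all lie within 1.5 percentage points (west / east / north-west / south-east / all alike)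
2. target at the end, in percent of the starting material charged, west
3. target at the end, in percent of the starting material charged, east
4. target at the end, in percent of the starting material charged, north-west
5. target at the end, in percent of the starting material charged, south-east

- amounts and yields of target count crystals too
- a doubled species enters its step squared and goes two at a time
- given per volume of solution although it is solid: crystals
- run time (west): 2.0 min

Starting material took up one reagent to give target, reversibly, or two reagent to give side product, and target above its solubility left as crystals. Both branches carry [starting material], so when I divided one forward rate by the other, it dropped out and time with it: what remained was 0.045 L mol⁻¹ s⁻¹ over 0.15 L² mol⁻² s⁻¹ times [reagent], which stood at 1.20 at the start in east. I carried this quotient as the branch ratio, target formed by the forward step per side product formed, a selectivity factor.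

At the start in east it gave target a share of 54.5% of the two forward rates. Both branches together gave starting material a half-life of 33.6 s at the charged reagent. With reagent taken at its middle level, as if pseudo-first-order, I reckoned that 86.8% reacted, and with the opening share held throughout I committed to 47.3% target in east. Supposing reagent in west at half its charge gave a ratio of 2.40, higher than east's opening one, but the ratio holds no time, so my reckoning stopped there, without a ranking.

The forecast gave east as highest, with 43% there, 40.5% in west, 36% in north-west and 33% in south-east, holding of east that “its high reagent costs selectivity, but it converts fastest”.

East came out highest at 43.0%, with west at 40.1%, north-west at 35.3% and south-east at 32.8%. My east figure stood above that, and east kept 25.3% of its starting material where I had left 13.2%.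

    starting material + reagent ⇌ target (K1 = 6.2 L mol⁻¹, k1 = 0.045 L mol⁻¹ s⁻¹)
    starting material + 2 reagent → side product (k2 = 0.15 L² mol⁻² s⁻¹)
    crystals ⇌ target, rate k3*(cs3 - [target]) while solid is left; crystals form when [target] > cs3 (cs3 = 6.2 mM, k3 = 0.21 s⁻¹)

A neighbour of east was charged with 0.620 equiv of reagent, and there the same quotient stood at 4.84 at the start, higher than the 1.20 of east. At the end that neighbour read 17.3% target and 3.66% side product, more target per side product than east, and it still held 79.0% of its starting material.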